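An excess of 80% means 0.111 parts of left-handed substrate per part of right-handed substrate. The question was whether the flask could reach that ratio as charged, or whether it needed more free catalyst.

the same everywhere: impurity 2.2 mM

| flask | left-handed substrate | right-handed substrate | reagent | free catalyst | remark | time |
|---|---|---|---|---|---|---|
| beta | 0.11 M | 0.11 M | 0.22 M | 8.7 mM | run made earlier |  |
| gamma | 0.11 M | 0.11 M | 0.22 M | 20 mM | run made earlier |  |
| alpha | 0.17 M | 0.17 M | 0.22 M | 13 mM | run made earlier |  |
| flask | 0.11 M | 0.11 M | 0.220 M | 13 mM |  | 10 h |

| run | time / h | right-handed substrate / % | left-handed substrate / % |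
|---|---|---|---|
| beta | 1.50 | 50.1 | 24.3 |
| beta | 3.00 | 49.9 | 19.5 |
| beta | 5.00 | 48.8 | 14.5 |
| beta | 6.00 | 49.9 | 12.1 |
| beta | 8.00 | 49.4 | 8.0 |
| beta | 10.0 | 48.6 | 6.8 |
| beta | 12.0 | 48.3 | 5.1 |
| gamma | 1.00 | 49.2 | 12.7 |
| gamma | 1.33 | 49.3 | 11.3 |
| gamma | 2.00 | 49.1 | 8.4 |
| gamma | 3.00 | 48.5 | 6.5 |
| gamma | 5.00 | 48.1 | 2.5 |
| gamma | 8.00 | 47.4 | 0.3 |
| gamma | 12.0 | 46.7 | 0.8 |
| alpha | 1.00 | 49.3 | 21.2 |
| alpha | 2.00 | 49.3 | 17.9 |
| alpha | 3.00 | 48.9 | 14.5 |
| alpha | 6.00 | 48.9 | 9.0 |
| alpha | 12.0 | 48.5 | 4.4 |

(each reading ± 0.5 percentage points)

- free catalyst is single-handed; left-handed substrate and right-handed substrate are mirror images of each other, charged as a racemate, each of them at the stated concentration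

* whether the excess of right-handed substrate over left-handed substrate among what is left of the two reaches 80% by 10 h (yes / no)
* the highest excess of right-handed substrate over left-handed substrate among what is left of the two up to 10 h

From beta at 12.0 h and gamma at 5.00 h I read 72.0, with wide scatter, for the selectivity factor, the logarithm of the surviving fraction of left-handed substrate divided by that of right-handed substrate. Time drops out of this quotient, so it links the two substrates directly. Putting the wanted ratio into it, I reckoned that the flask would reach the excess with 48.5% of the total charge left as right-handed substrate, and with 46.1% of the charge reacted.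

The factor says nothing about the hour, so I turned to the runs. Beta, with 8.7 mM of free catalyst, stood at an excess of 75.5% at 10.0 h, short of the wanted one. The wanted excess needs left-handed substrate at 5.39% of the charge, and beta read below that at 12.0 h, gamma, with 20 mM, at 5.00 h. Taking the hours to go inversely with free catalyst minus impurity, which is my assumption, these give the flask, with 13 mM, 7.22 h and 8.24 h, both within 10 h. Alpha carries a heavier charge, 0.17 M of each substrate, so I did not carry its hours over. I left the flask's charge and time as they stood.

The forecast said yes, with a top of 91%, noting of the tail constants that “Both scale with catalyst minus impurity”.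

The flask gave yes, with a top of 90.6%.

    reagent + free catalyst + left-handed substrate → free catalyst + left-handed product (k = 0.683 L² mol⁻² s⁻¹)
    reagent + free catalyst + right-handed substrate → free catalyst + right-handed product (k = 0.00850 L² mol⁻² s⁻¹)
    left-handed product ⇌ right-handed product (k = 5.00 × 10⁻⁵ s⁻¹)
    free catalyst ⇌ dormant form (K = 13.0, k = 0.00198 s⁻¹)
    free catalyst + impurity → spent catalyst (k = 1.09 L mol⁻¹ s⁻¹)

The flask reached the wanted excess at 6.23 h with 46.0% of the charge reacted, against my reckoned 46.1%, so it can be charged as listed and followed by conversion. On alpha at 12.0 h, with left-handed substrate at 4.4%, the same factor gives right-handed substrate at 48.3%, and the reading was 48.5%.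

The numbers in the tables were generated by integration on assumed constants; noise was put on by code.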